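**Retrosynthetic overview** (gibberellane numbering: C6 = CH carrying the carboxyl, C8 = quaternary carbon, C9 = benzylic CH, C13 = carbinol carbon, C14 = one-carbon bridge, C15 = ring-D CH2, C16/C17 = exo-methylene)
1. Pharbinilic acid ⇐ saponification with C6 equilibration, C16 methylenation and C9 deformylation ⇐ bridged 13-hydroxy-16-ketone 16.
2. Rings C and D (the bicyclo[3.2.1]octane) are closed together from the spiro[cyclobutane-indane] 14 by a Michael addition (C9–C11) followed by a strain-driven α-ketol 1,2-shift (C13–C14).
3. Enabling feature: in ring D both C14 and C15 are CH2 groups on the quaternary C8, and C13(OH) is vicinal to C16, so ring D is a ring-expanded 1-acylcyclobutanol once C16 is at the ketone level; C9 is a benzylic CH of ring B that can carry a removable formyl group and act as the enolate donor toward C11.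
4. 14 ⇐ acryloyl-anion addition and Wittig homologation on spiro-indanone 11 ⇐ ring B by ester α-arylation after alkylation at C8 ⇐ Friedel–Crafts acylation of benzofuran 4.
5. Order of ring formation: ring A (bought), furan, cyclobutane (bought), ring B, then rings C and D together.

Key step: step 10

Remark: the facial sense of the cinchona-ammonium catalyst in step 10 is not asserted; the choice between the two pseudoenantiomeric salts would be made by trial.

**Step 1**
Reactants: 1 3-bromo-2-methylphenol
Product: 2 4-bromo-2-hydroxy-3-methylbenzaldehyde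
Conditions: MgCl2, Et3N, (CH2O)n, MeCN, reflux
Reagents that add atoms: paraformaldehyde (as formaldehyde), C=O
Why: Magnesium-phenoxide-directed ortho-formylation can only go to the one free ortho position, the hydroxymethyl intermediate being oxidised in situ by a second equivalent of formaldehyde.

**Step 2**
Reactants: 2 4-bromo-2-hydroxy-3-methylbenzaldehyde
Product: 4 ethyl 6-bromo-7-methyl-1-benzofuran-3-carboxylate, via hemiacetal 3 (not isolated)
Conditions: N2CHCO2Et, HBF4·OEt2 (cat.), CH2Cl2, rt; then conc. H2SO4
Reagents that add atoms: ethyl diazoacetate, CCOC(=O)C=[N+]=[N-]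
Why: Acid-catalysed addition of the diazo ester to the aldehyde with 1,2-aryl shift gives a 3-hydroxyacrylate that closes onto the phenol to hemiacetal 3, which H2SO4 dehydrates to the aromatic furan (salicylaldehyde to benzofuran-3-carboxylate annulation).

**Step 3**
Reactants: 4 ethyl 6-bromo-7-methyl-1-benzofuran-3-carboxylate; 5 3-oxocyclobutane-1-carboxylic acid
Product: 7 ethyl 6-bromo-7-methyl-5-(3-oxocyclobutane-1-carbonyl)-1-benzofuran-3-carboxylate, via acid chloride 6 (not isolated)
Conditions: 5, (COCl)2, DMF (cat.), CH2Cl2, 0 °C to rt; then 4, AlCl3, ClCH2CH2Cl, 0 to 50 °C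
Reagents that add atoms: none
Why: Friedel–Crafts acylation should go to C5 of the benzofuran, para to the ring oxygen and ortho to bromine, because C6 and C7 are blocked, C4 is peri to the ester and C2 is the deactivated β-carbon of a vinylogous carbonate.

**Step 4**
Reactants: 7 ethyl 6-bromo-7-methyl-5-(3-oxocyclobutane-1-carbonyl)-1-benzofuran-3-carboxylate
Product: 8 ethyl 6-bromo-5-(3,3-diethoxycyclobutane-1-carbonyl)-7-methyl-1-benzofuran-3-carboxylate
Conditions: HC(OEt)3, EtOH, TsOH (cat.), rt
Reagents that add atoms: ethanol, CCO; triethyl orthoformate, CCOC(OCC)OCC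
Why: Acid-catalysed ketalisation is selective for the strained, unhindered cyclobutanone over the conjugated, hindered aryl ketone, and the ethanol-based reagents avoid scrambling of the ethyl esters.

**Step 5**
Reactants: 8 ethyl 6-bromo-5-(3,3-diethoxycyclobutane-1-carbonyl)-7-methyl-1-benzofuran-3-carboxylate
Product: 9 ethyl 6-bromo-5-{[3,3-diethoxy-1-(2-ethoxy-2-oxoethyl)cyclobutyl]carbonyl}-7-methyl-1-benzofuran-3-carboxylate
Conditions: LiN(i-Pr)2, THF, −78 °C; BrCH2CO2Et, −78 to 0 °C
Reagents that add atoms: ethyl bromoacetate, CCOC(=O)CBr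
Why: The cyclobutyl methine is the only enolisable α-position of the aryl ketone, and C-alkylation of its lithium enolate with the reactive α-bromo ester creates the quaternary C8, which is not yet stereogenic because the two ring methylenes are identical.

**Step 6**
Reactants: 9 ethyl 6-bromo-5-{[3,3-diethoxy-1-(2-ethoxy-2-oxoethyl)cyclobutyl]carbonyl}-7-methyl-1-benzofuran-3-carboxylate
Product: 10 diethyl 3',3'-diethoxy-8-methyl-5-oxo-5,7-dihydrospiro[indeno[5,6-b]furan-6,1'-cyclobutane]-3,7-dicarboxylate (racemic)
Conditions: Pd2(dba)3 (cat.), P(t-Bu)3·HBF4 (cat.), LiN(SiMe3)2, toluene, 70 °C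
Reagents that add atoms: none
Why: Intramolecular palladium-catalysed α-arylation of the ester enolate closes ring B in the 5-exo mode onto the aryl bromide, the ketone being non-enolisable, and the new C6 stereocentre is formed as a racemate and stays epimerisable.

**Step 7**
Reactants: 10 diethyl 3',3'-diethoxy-8-methyl-5-oxo-5,7-dihydrospiro[indeno[5,6-b]furan-6,1'-cyclobutane]-3,7-dicarboxylate
Product: 11 diethyl 8-methyl-3',5-dioxo-5,7-dihydrospiro[indeno[5,6-b]furan-6,1'-cyclobutane]-3,7-dicarboxylate (racemic)
Conditions: 1 M HCl, acetone/H2O, rt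
Reagents that add atoms: water, O
Why: Mild aqueous acid hydrolyses the diethyl ketal to the cyclobutanone without touching the ethyl esters.

**Step 8**
Reactants: 11 diethyl 8-methyl-3',5-dioxo-5,7-dihydrospiro[indeno[5,6-b]furan-6,1'-cyclobutane]-3,7-dicarboxylate
Product: 12 diethyl 3'-hydroxy-3'-(1-methoxypropa-1,2-dien-1-yl)-8-methyl-5-oxo-5,7-dihydrospiro[indeno[5,6-b]furan-6,1'-cyclobutane]-3,7-dicarboxylate (allenyl group cis to C5 across the cyclobutane; racemic at C7)
Conditions: CH2=C=CHOMe, n-BuLi, THF, −78 °C; then 11, −78 °C; aq. NH4Cl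
Reagents that add atoms: methoxyallene, COC=C=C
Why: 1-Methoxyallenyllithium, an acryloyl anion equivalent, should add to the strained cyclobutanone much faster than to the neopentyl aryl ketone or the esters, and from the face anti to the bulkier ester-bearing carbon, which places the new carbon substituent cis to the ketone carbon C5 (C9 in gibberellane numbering) and the hydroxyl cis to C7 (C6).

**Step 9**
Reactants: 12 diethyl 3'-hydroxy-3'-(1-methoxypropa-1,2-dien-1-yl)-8-methyl-5-oxo-5,7-dihydrospiro[indeno[5,6-b]furan-6,1'-cyclobutane]-3,7-dicarboxylate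
Product: 14 diethyl 5-formyl-3'-hydroxy-8-methyl-3'-(prop-2-enoyl)-5,7-dihydrospiro[indeno[5,6-b]furan-6,1'-cyclobutane]-3,7-dicarboxylate (acryloyl cis to C5; C5 and C7 epimers), via bis-enol ether 13 (not isolated)
Conditions: Ph3P(CH2OMe)Cl, KN(SiMe3)2, THF, 0 to 45 °C; then 2 M HCl, THF, rt
Reagents that add atoms: (methoxymethyl)triphenylphosphonium chloride, COC[P+](c1ccccc1)(c1ccccc1)c1ccccc1.[Cl-]; water, O
Why: Wittig methoxymethylenation of the non-enolisable aryl ketone gives enol ether 13, and one aqueous acid treatment hydrolyses both enol ethers, unmasking the C9 formyl group (its configuration is irrelevant) and the α′-hydroxy vinyl ketone.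

**Step 10**
Reactants: 14 diethyl 5-formyl-3'-hydroxy-8-methyl-3'-(prop-2-enoyl)-5,7-dihydrospiro[indeno[5,6-b]furan-6,1'-cyclobutane]-3,7-dicarboxylate
Product: 16 diethyl 9-formyl-16-oxo-17-norpharbinilate (formyl in the place of H9; C6 epimers), via bicyclo[4.1.1]octane ketol 15 (not isolated)
Conditions: N-(9-anthracenylmethyl)-O-allylcinchonidinium or -cinchoninium bromide (cat.; whichever pseudoenantiomer delivers (9S)-16), Cs2CO3, toluene, −20 to 40 °C
Reagents that add atoms: none
Why: Proposed new method: under solid–liquid phase-transfer conditions the α-aryl aldehyde is by far the most acidic site of 14, so its C9 enolate, ion-paired with the chiral ammonium cation, forms first and adds to C11 of the α′-hydroxy vinyl ketone to give bridged ketol 15, and only then does the tertiary cyclobutanol alkoxide trigger an α-ketol (acyloin) 1,2-shift of the cyclobutane methylene C14 from C16 to the C13 carbonyl, which releases the four-ring strain. The closest known reactions are the cinchona-ammonium-catalysed phase-transfer Michael addition of indanone-type enolates to vinyl ketones and the base-mediated ring expansion of 1-acylcyclobutanols to 2-hydroxycyclopentanones; their coupling in one operation through a bicyclo[4.1.1]octane intermediate is not known. The Michael addition closes a seven-membered carbocycle in the 7-endo-trig mode across the 1,3-positions of the cyclobutane, and the 1,2-shift expands the cyclobutane to the five-membered ring D and thereby also creates the six-membered ring C. C9 is the only stereocentre that must be controlled and is set by the catalyst, which shields one face of the flat, aryl-conjugated enolate; the bridgeheads C8 and C13 then follow from the geometry of the bicyclo[3.2.1]octane, and C6 is left epimerisable and is set in step 13. Two selectivities are needed: conjugate addition before rearrangement, which the large acidity gap between the aldehyde α-H and the tertiary OH should secure, and the methylene syn to the new C9–C11 bond as the migrating one-carbon bridge, which should be secured thermodynamically because bridged acyloins equilibrate by further 1,2-shifts under base and the cis B/C-fused ketol is expected to be the more stable isomer.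

**Step 11**
Reactants: 16 diethyl 9-formyl-16-oxo-17-norpharbinilate
Product: 17 diethyl 16-oxo-17-norpharbinilate (C6 epimers)
Conditions: RhCl(PPh3)3 (stoichiometric), toluene, 110 °C
Reagents that add atoms: none
Why: Tsuji–Wilkinson decarbonylation of the non-enolisable aldehyde proceeds through acyl-rhodium hydride formation, CO extrusion and C–H reductive elimination with retention, so hydrogen takes the place of the formyl group and C9 keeps the configuration set in step 10.

**Step 12**
Reactants: 17 diethyl 16-oxo-17-norpharbinilate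
Product: 18 diethyl pharbinilate (C6 epimers)
Conditions: Zn, CH2Br2, TiCl4, THF/CH2Cl2, 0 °C to rt
Reagents that add atoms: dibromomethane, BrCBr
Why: The non-basic Lombardo methylenation converts the hindered, enolisable C16 ketone next to the free tertiary alcohol into the exocyclic methylene without acyloin rearrangement, while the esters are inert.

**Step 13**
Reactants: 18 diethyl pharbinilate
Product: 19 pharbinilic acid
Conditions: LiOH, EtOH/H2O, 60 °C; then cold 1 M HCl to pH 3
Reagents that add atoms: lithium hydroxide, [Li+].[OH-]; water, O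
Why: Under hydroxide in ethanol the benzylic C6 ester should equilibrate through its enolate to the more stable epimer, with the carboxyl group on the face of H9 and C15 and away from the C9–C11 bond, before this hindered ester is saponified together with the furan ester, and cautious acidification gives the target.

**Compound list**
1 | 3-bromo-2-methylphenol | Cc1c(O)cccc1Br | starting material
2 | 4-bromo-2-hydroxy-3-methylbenzaldehyde | O=Cc1ccc(Br)c(C)c1O | intermediate
3 | ethyl 6-bromo-2-hydroxy-7-methyl-2,3-dihydro-1-benzofuran-3-carboxylate (hemiacetal, stereoisomer mixture, not isolated) | CCOC(=O)C1C(O)Oc2c(C)c(Br)ccc21 | intermediate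
4 | ethyl 6-bromo-7-methyl-1-benzofuran-3-carboxylate | CCOC(=O)c1coc2c(C)c(Br)ccc12 | intermediate
5 | 3-oxocyclobutane-1-carboxylic acid | O=C1CC(C(=O)O)C1 | starting material
6 | 3-oxocyclobutane-1-carbonyl chloride (not isolated) | O=C1CC(C(=O)Cl)C1 | intermediate
7 | ethyl 6-bromo-7-methyl-5-(3-oxocyclobutane-1-carbonyl)-1-benzofuran-3-carboxylate | CCOC(=O)c1coc2c(C)c(Br)c(C(=O)C3CC(=O)C3)cc12 | intermediate
8 | ethyl 6-bromo-5-(3,3-diethoxycyclobutane-1-carbonyl)-7-methyl-1-benzofuran-3-carboxylate | CCOC(=O)c1coc2c(C)c(Br)c(C(=O)C3CC(OCC)(OCC)C3)cc12 | intermediate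
9 | ethyl 6-bromo-5-{[3,3-diethoxy-1-(2-ethoxy-2-oxoethyl)cyclobutyl]carbonyl}-7-methyl-1-benzofuran-3-carboxylate | CCOC(=O)CC1(C(=O)c2cc3c(C(=O)OCC)coc3c(C)c2Br)CC(OCC)(OCC)C1 | intermediate
10 | diethyl 3',3'-diethoxy-8-methyl-5-oxo-5,7-dihydrospiro[indeno[5,6-b]furan-6,1'-cyclobutane]-3,7-dicarboxylate, racemic | CCOC(=O)C1c2c(C)c3occ(C(=O)OCC)c3cc2C(=O)C12CC(OCC)(OCC)C2 | intermediate
11 | diethyl 8-methyl-3',5-dioxo-5,7-dihydrospiro[indeno[5,6-b]furan-6,1'-cyclobutane]-3,7-dicarboxylate, racemic | CCOC(=O)C1c2c(C)c3occ(C(=O)OCC)c3cc2C(=O)C12CC(=O)C2 | intermediate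
12 | diethyl 3'-hydroxy-3'-(1-methoxypropa-1,2-dien-1-yl)-8-methyl-5-oxo-5,7-dihydrospiro[indeno[5,6-b]furan-6,1'-cyclobutane]-3,7-dicarboxylate, allenyl cis to C5 and hydroxyl cis to C7 across the cyclobutane, racemic at C7 | CCOC(=O)C1c2c(C)c3occ(C(=O)OCC)c3cc2C(=O)[C@@]12C[C@](O)(C(OC)=C=C)C2 | intermediate
13 | 5-(methoxymethylidene) analogue of 12 (E/Z mixture, not isolated) | CCOC(=O)C1c2c(C)c3occ(C(=O)OCC)c3cc2C(=COC)[C@@]12C[C@](O)(C(OC)=C=C)C2 | intermediate
14 | diethyl 5-formyl-3'-hydroxy-8-methyl-3'-(prop-2-enoyl)-5,7-dihydrospiro[indeno[5,6-b]furan-6,1'-cyclobutane]-3,7-dicarboxylate, acryloyl cis to C5, epimers at C5 and C7 | CCOC(=O)C1c2c(C)c3occ(C(=O)OCC)c3cc2C(C=O)[C@@]12C[C@](O)(C(=O)C=C)C2 | intermediate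
15 | Michael adduct: bicyclo[4.1.1]octane ketol in which quaternary C9 (formyl, aryl, C8, C11) is bridged through C11–C12–C13(=O) to the cyclobutanol carbon C16; C6 epimers (not isolated) | O=C1CC[C@@]2(C=O)c3cc4c(C(=O)OCC)coc4c(C)c3C(C(=O)OCC)[C@]25C[C@@]1(O)C5 | intermediate
16 | diethyl 9-formyl-16-oxo-17-norpharbinilate: bicyclo[3.2.1]octane with 13-OH and 16-ketone, formyl in the place of H9, C6 epimers | O=C1C[C@]23C[C@@]1(O)CC[C@@]2(C=O)c1cc2c(C(=O)OCC)coc2c(C)c1C3C(=O)OCC | intermediate
17 | diethyl 16-oxo-17-norpharbinilate, C6 epimers | O=C1C[C@]23C[C@@]1(O)CC[C@H]2c1cc2c(C(=O)OCC)coc2c(C)c1C3C(=O)OCC | intermediate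
18 | diethyl pharbinilate, C6 epimers | C=C1C[C@]23C[C@@]1(O)CC[C@H]2c1cc2c(C(=O)OCC)coc2c(C)c1C3C(=O)OCC | intermediate
19 | pharbinilic acid | C=C1C[C@]23C[C@@]1(O)CC[C@H]2c1cc2c(C(=O)O)coc2c(C)c1[C@@H]3C(=O)O | target

**Step count and risks**
Total steps: 13. Longest linear sequence: 13 (from 1).

Steps most likely to fail:

1. Step 10 (Proposed new method). Three things may go wrong: the ion-paired enolate may add with poor facial discrimination; ring expansion of 14 may start before the C–C bond is formed; the first acyloin shift may deliver the trans-fused bridge without later equilibration. Fallback with known chemistry, the two bonds being made in separate operations: 14 is condensed with (R)-1-phenylethylamine (its antipode if the facial sense is the opposite) to the chiral imine F1. On warming in THF its secondary enamine tautomer undergoes the intramolecular aza-ene-type Michael addition known for such imines and gives the bridged imine F2 with the quaternary C9. Aqueous acetic acid releases the amine and gives 15, now isolated. KOt-Bu in t-BuOH/THF then effects the classical α-ketol ring expansion and equilibration to 16, where the main route is rejoined.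

2. Step 8. The basic allenyllithium may attack the aryl ketone or deprotonate next to the ester, and facial selectivity at the cyclobutanone may be insufficient. Fallback, with the order of events changed so that no second ketone is present: from 10 the C9 ketone is first homologated with Ph3P=CHOMe to enol ether F3. Aqueous HCl hydrolyses enol ether and ketal to keto aldehyde F4. The aldehyde is masked in situ as its lithium enolate with one equivalent of LiN(SiMe3)2, and 1-methoxyallenyllithium is added to the only remaining ketone to give allenyl carbinol F5. Aqueous HCl hydrolysis of the allenyl ether returns 14.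

3. Step 6. Oxidative addition may be slow and hydrodebromination may compete at the doubly ortho-substituted aryl bromide. Fallback, with ring B closed at the C6–C8 bond instead of the C6–aryl bond: from 8 the bromide is coupled with BrZnCH2CO2Et (Pd2(dba)3, XPhos; Reformatsky–Negishi coupling) to aryl acetate F6. Its ester/ketone bis-enolate (LiN(i-Pr)2) is oxidised with copper bis(2-ethylhexanoate) in an intramolecular enolate heterocoupling that forms C6–C8 and gives 10.

**Further compounds**
F1 | step 10 | N-[(R)-1-phenylethyl]imine of aldehyde 14 | CCOC(=O)C1c2c(C)c3occ(C(=O)OCC)c3cc2C(C=N[C@H](C)c2ccccc2)[C@@]12C[C@](O)(C(=O)C=C)C2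
F2 | step 10 | N-[(R)-1-phenylethyl]imine of bridged ketol 15 | O=C1CC[C@@]2(C=N[C@H](C)c6ccccc6)c3cc4c(C(=O)OCC)coc4c(C)c3C(C(=O)OCC)[C@]25C[C@@]1(O)C5
F3 | step 8 | diethyl 3',3'-diethoxy-5-(methoxymethylidene)-8-methyl-5,7-dihydrospiro[indeno[5,6-b]furan-6,1'-cyclobutane]-3,7-dicarboxylate | CCOC(=O)C1c2c(C)c3occ(C(=O)OCC)c3cc2C(=COC)C12CC(OCC)(OCC)C2
F4 | step 8 | diethyl 5-formyl-8-methyl-3'-oxo-5,7-dihydrospiro[indeno[5,6-b]furan-6,1'-cyclobutane]-3,7-dicarboxylate | CCOC(=O)C1c2c(C)c3occ(C(=O)OCC)c3cc2C(C=O)C12CC(=O)C2
F5 | step 8 | diethyl 5-formyl-3'-hydroxy-3'-(1-methoxypropa-1,2-dien-1-yl)-8-methyl-5,7-dihydrospiro[indeno[5,6-b]furan-6,1'-cyclobutane]-3,7-dicarboxylate (allenyl cis to C5) | CCOC(=O)C1c2c(C)c3occ(C(=O)OCC)c3cc2C(C=O)[C@@]12C[C@](O)(C(OC)=C=C)C2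
F6 | step 6 | ethyl 5-(3,3-diethoxycyclobutane-1-carbonyl)-6-(2-ethoxy-2-oxoethyl)-7-methyl-1-benzofuran-3-carboxylate | CCOC(=O)Cc1c(C(=O)C2CC(OCC)(OCC)C2)cc2c(C(=O)OCC)coc2c1C
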